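**A turnover budget.** The slowing of the earlier runs is taken here as an enzyme using up a budget of turnovers (a total turnover number), since the cedar run's conversion at 8.00 h reads twice the larch run's, while per enzyme it reads lower, at 874 turnovers against 1040.

common to all: second substrate 0.0475 M; enzyme 10 µM

|  | starting material | remark |
|---|---|---|
| cedar | 0.034 M | run made earlier |
| larch | 0.075 M | run made earlier |
| flask | 0.050 M |  |

- cedar (time / h: product / %, starting material / %): 0.667: 4.3, 94.9; 1.33: 8.3, 91.0; 3.00: 16.6, 84.4; 8.00: 25.7, 73.5
- larch (time / h: product / %, starting material / %): 2.00: 8.2, 91.9; 4.00: 11.6, 88.8; 6.00: 12.9, 87.4; 8.00: 13.9, 86.6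

(each reading ± 0.5 percentage points)

* apparent order in second substrate when 20% of the starting material are converted (percent change of the rate of making product for one percent more second substrate charged)

- no earlier run changes the charge of second substrate; that part of a forecast is a guess

**One number.** The shrinking steps of the larch run, extended as a geometric tail, put the budget at 21.8% of the flask's charge, so the spent share, product made over product the budget allows, is 0.918 at 20% conversion.

**Is it enough?** That share holds no second substrate, so on this reckoning more charge leaves the working enzyme at that conversion unchanged, but by subtraction the flask still has 78.9% of its second substrate there, and if the rate goes in proportion to the second substrate present, one percent more charge gives an order of 1.27.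

**The flask.** The forecast, reasoning that near equilibrium the net rate is “a small difference of two terms”, gives 3; the flask gives 1.1, less than the reckoned value.

    ternary complex → enzyme + product (k = 0.820 s⁻¹)
    second substrate + starting complex ⇌ ternary complex (K = 11.0 M⁻¹, k = 43.0 M⁻¹ s⁻¹)
    starting material + enzyme ⇌ starting complex (K = 9.90 M⁻¹, k = 180 M⁻¹ s⁻¹)
    second substrate + starting complex → spent catalyst (k = 0.00680 M⁻¹ s⁻¹)

**The spending.** By 4.00 h the flask held 15.0% product and 68.3% spent catalyst, against a spent share of 0.688, with 84.2% of its second substrate unbound. The cedar run's last reading gives a spent share of 0.802. At 80.0 h the flask held 100% spent catalyst and 21.9% product.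

The runs were generated by integration with constants of no real substance; the scatter is artificial.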